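Every form of the complex came out of one charge of starting complex, so the fractions of that charge had to add to one, and I counted the complex with two exchanged as such a fraction. Incoming ligand replaced leaving ligand on the complex, once and then again.

the same everywhere: starting complex 0.050 M
- summer: incoming ligand 0.083 M; leaving ligand 0.050 M; capture agent 5 mM; run made earlier
- north-east: incoming ligand 0.0550 M; leaving ligand 0.0500 M; capture agent 5.00 mM; time 10 h
- north-west: incoming ligand 0.0550 M; leaving ligand 0.0800 M; capture agent 5.00 mM; time 10 h
- south-west: incoming ligand 0.0550 M; leaving ligand 0.120 M; capture agent 5.00 mM; time 10 h
- south: incoming ligand 0.0550 M; leaving ligand 0.150 M; capture agent 5.00 mM; time 10 h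
- north: incoming ligand 0.0550 M; leaving ligand 0.250 M; capture agent 5.00 mM; time 10 h

summer run (percent of the starting complex charged): time / h: complex with two exchanged / % = 0.500: 0.1; 0.833: 0.3; 1.50: 0.9; 3.00: 2.2; 6.00: 5.4

(each reading ± 0.3 percentage points)

- what was read earlier has a scatter of 0.3 percentage points, one standard deviation
- "hardly changes" means that all values lie within two and a half points (for a concentration: within two and a half percent of the largest)
- no earlier run changes the charge of incoming ligand; that part of a forecast is a guess
- no earlier run changes the charge of leaving ligand; that part of a forecast is a guess

- [complex with two exchanged] at the end for north-east, north-west, south-west, south, north, in this order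
- the shape of the row from first to last (falls, then rises / hardly changes / falls all the way / rises all the way / rises, then falls)

The quantity to watch was the steady gain, the fraction of the charge added per hour as complex with two exchanged once the summer curve ran straight. Between its last two readings this was 0.0107 /h, a reading that carries their scatter. That line reached zero at 0.937 h, so I took the lag as the time needed to build the complex with one exchanged. Extended to 10 h, the summer line gave 9.67%.

I reckoned two extreme flasks. In the first, I let leaving ligand do nothing, so the row stayed flat. I reckoned its level at 6.41% with the gain following incoming ligand to the first power, or 4.24% with the square. In the second, the product followed the inverse of the leaving-ligand charge, so north held 0.200 of the north-east fraction. Both charge effects were guesses, since no earlier run varied either one. I committed to the square, with two exchanges each using incoming ligand, and so to 4.24% for north-east. I placed the row nearer the flat flask because the summer gain read no slower as the exchanges released leaving ligand: 0.00867 /h earlier was less than the later 0.0107 /h. So I expected north to keep more than 0.5 of the north-east fraction.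

The forecast differed. It gave 0.003 M for north-east, which is 6.00% of the charge, and 8.000 × 10⁻⁴ M for north, a ratio of 0.267. It expected that “the product falls steadily along the row”, so its shape was falls all the way.

The flasks gave 0.00203 M, 0.00197 M, 0.00186 M, 0.00177 M and 0.00145 M, so the shape was falls all the way.

    starting complex + incoming ligand ⇌ leaving ligand + complex with one exchanged (K = 5.32, k = 0.00158 /M/s)
    complex with one exchanged + incoming ligand ⇌ leaving ligand + complex with two exchanged (K = 2.10, k = 1.01 × 10⁻⁴ /M/s)
    leaving ligand + starting complex → side product (k = 1.32 × 10⁻⁴ /M/s)
    complex with one exchanged + capture agent → trapped intermediate (k = 0.00123 /M/s)

At the end, the complex with one exchanged stood at 47.2% in north-east and 22.0% in north. From 5.00 h to 10.0 h, the complex with two exchanged in north-east gained 0.00407 /h, which is 0.380 of the summer steady gain, against a squared charge ratio of 0.439. Over the same hours, the complex with two exchanged in north gained 0.00255 /h, which is 0.238 of the summer steady gain.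

All runs are simulated for substances that don't exist; noise was put on by code.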